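Numbering: the side chain is numbered C1' (benzylic) to C16' (CH2OH); TBS = tert-butyldimethylsilyl; compounds are 1–28.

## The problem

Target 28 is a 2-methylhydroquinone with an unbranched sixteen-carbon chain on C6, so no ring has to be built beyond a commercial arene. The task is the controlled assembly of a skipped polyene with four trisubstituted E alkenes (C2'=C3', C6'=C7', C10'=C11', C14'=C15') separated by pairs of methylenes. The only stereocentre is the secondary carbinol C5' (S). Nothing else in the molecule can direct it, so it has to come from an external chiral reagent or catalyst. Because C5' is allylic to C6'=C7', it ionises easily, and any step that develops positive charge there threatens its configuration and the position of the alkene. The hydroquinone is oxidised by air and, as a free phenol, adds to the C2'=C3' alkene under acid to give chromans; C1' is benzylic and allylic at once. The primary allylic alcohol at C16' and the E alkenes rule out strongly cationic or radical conditions late in the route. The feature that opens the molecule is the C8'–C9' bridge: both carbons are allylic methylenes (to C6'=C7' and C10'=C11'), each is naturally an allylic electrophile, and a removable sulfonyl group on C9' reverses its polarity. C7' and C11' are fully substituted, which disfavours SN2′ attack in the union and directs the later removal of sulfur.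

## Retrosynthesis

**28 ⇒ 27 ⇒ 26 ⇒ 25 (protecting groups only).** No skeletal bond is cut; two aryl methyl ethers and two silyl ethers are added.
- The free hydroquinone cannot pass through AlMe3, n-BuLi or LiBHEt3, whereas methyl ethers are inert to all three.
- Oxidative demethylation of diol 26 with (NH4)2Ce(NO3)6 gives quinone 27, and neutral Na2S2O4 reduction gives 28 as the last operation, so the air-sensitive hydroquinone is exposed only once.
- Acetal protection of the phenols was set aside because its acidic removal would endanger the C5' carbinol and invite chroman formation.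
- Both alcohols are carried as TBS ethers in 25 and released together by fluoride. The oxidation must spare four alkenes and two allylic alcohols.

**25 ⇒ 24 ⇒ 18 + 22 (C9'–S, then C8'–C9').** Sulfone 24 carries a phenylsulfonyl group on C9'. Cutting C8'–C9' gives allylic bromide 18 (arene to C8', with the C5' stereocentre) and sulfone 22 (C9'–C16'), joined through lithiated sulfone 23.
- Against C12'–C13': that is the same kind of bond but would leave nearly all the complexity in one piece.
- Against C4'–C5': a prenyl-type allyl metal would have to react at its α-carbon next to the stereocentre, against its normal γ-selectivity.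
- The sulfone is on C9', not C8'. An anion at C8' would be an allyl anion with carbanion character at C6', next to the C5' oxygen, and would eliminate silanolate. Its palladium allyl complex would also have two secondary termini.
- With the sulfone on C9' the allyl system ends at the fully substituted C11', so hydride should be delivered to C9'.
- The forward reaction must give α-alkylation, SN2 rather than SN2′, and leave the E alkenes and the C5' ether alone.

**18 ⇒ 17 ⇒ 16 (functional-group changes).** Bromide 18 comes from allylic alcohol 17 under neutral Appel conditions, and 17 from bis-silyl ether 16 by cleavage of the primary TBS ether only. Using the same silyl group on both oxygens saves a protecting-group exchange. The forward step relies on the steric difference between the primary C8' ether and the secondary C5' ether.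

**16 ⇒ 14 + 6 (C1'–C2' and C3'–CH3).** Zirconium-catalysed carboalumination of alkyne 14 adds methyl and aluminium syn, giving alkenylalane 15, which is benzylated by chloride 6.
- This makes the C2'=C3' E alkene, the C3' methyl group and the bond to the benzylic carbon in one flask.
- Cutting the aryl–C1' bond instead (aryl metal plus allylic halide) would need a separately made E allylic halide and would risk SN2′ attack.
- The precursors are a seven-carbon alkyne and a simple benzylic chloride. The reaction must tolerate two silyl ethers and leave the existing trisubstituted alkene untouched.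

**14 ⇒ 13 ⇒ 11 (C4'–C5', the stereocentre).** Alcohol 13 is the propargylation product of enal 11, formed through borate ester 12.
- The aldehyde carbon becomes C5', and the catalyst decides the configuration on a small, easily analysed molecule.
- Reduction of a C5' ketone was set aside: the β,γ-alkynyl enone would isomerise to an allene.
- Vinyl addition to a β,γ-unsaturated aldehyde was set aside for the same instability.
- The forward step needs Si-face addition and reaction of the allenyl reagent through its γ-carbon.

**11 ⇒ 10 ⇒ 9 ⇒ 8 ⇒ 7 (the C5'–C8' unit).** Enal 11 comes from prenyl acetate 7 by allylic oxidation of the E methyl group (8), silylation (9), deacetylation (10) and oxidation. This gives the C5 unit with defined E geometry and with its two ends differentiated from the first step, which a Wittig-type construction would not do as cleanly.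

**6 ⇒ 5 ⇒ 4 ⇒ 3 ⇒ 1 (arene).** Chloride 6 comes from alcohol 5, aldehyde 4 and salicylaldehyde 3, made by ortho-formylation of phenol 1 through hydroxymethyl intermediate 2. The phenol directs the new carbon to its only free ortho position. Electrophilic substitution or lithiation of the corresponding dimethyl ether would give mixtures of regioisomers.

**22 ⇒ 21 ⇒ 20 ⇒ 19 (tail).** Sulfone 22 is the silyl ether of hydroxy sulfone 21, obtained by allylic oxidation of geranyl phenyl sulfone 20, which comes from geranyl bromide 19 and sodium benzenesulfinate. Installing the sulfone first is shorter than oxidising a geranyl ester and exchanging the ester for sulfone later. The sulfonyl group also deactivates the nearer alkene, so oxidation should go to the distal E methyl group.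

## Roads not taken

**Alternative 1:** Here the arene is made last. The cut removes three ring bonds (C4–C5, C6–C1, C1–C2). The complete chain would be carried as terminal 1,4-enyne A2 and heated with the propenyl(methoxy)carbene complex of zerovalent chromium A3. Alkyne insertion, CO insertion and electrocyclisation (Dötz benzannulation) should give, after oxidative decomplexation, 4-methoxyphenol A1 with the chain ortho to the new hydroxyl.
- Merits: the ring's substitution pattern comes in one step, without the four-step preparation of chloride 6. The conditions are neutral, and A1 would enter the same oxidation–reduction endgame as 26. In ring construction this road is cleaner than the chosen one.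
- Weak points: it solves none of the chain problems. A2 already contains C5', all four alkenes and the C8'–C9' bond, so a union like step 17 would still be needed before it. It also puts a stoichiometric chromium reagent at the end of a fully linear sequence, on a substrate whose four alkenes can intercept the carbene or vinylketene intermediates. The C1' methylene of A2 is propargylic and allylic and isomerises easily to the allene.
- Comparison: the chosen route attaches the arene in the same operation that builds C2'=C3' (step 11) and stays convergent. It has to set against the Dötz road the separate synthesis of 6 and the handling of an electron-rich benzylic chloride.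

**Alternative 2:** The cut is C4'–C5'. The (S)-configured allylic glycolate A5 would be enolised so that chelation by the 4-methoxybenzyloxy group fixes the Z enolate, then silylated and rearranged through a chair (Ireland–Claisen) to acid A4. This creates C4'–C5', the E C2'=C3' alkene and the C5' configuration together.
- Merits: chirality transfer is reliable. Once the carbinol centre of A5 exists, C5' follows from a well-understood transition state and does not depend on how a catalyst treats a particular enal. Crystalline salts of A4 could raise optical purity. In this respect it is at least as good as step 9.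
- Weak points: an enantioselective step is still needed for the carbinol centre of A5. The carboxyl group of A4 must then be turned, over several operations including an E-selective olefination next to an epimerisable α-alkoxy centre, into the C6'=C7'–C8' unit that 17 already has. The 4-methoxybenzyl ether would have to be removed oxidatively beside an equally electron-rich dimethoxyarene.
- Comparison: this road ends at the same head fragment, needs the same C8'–C9' union afterwards, and is longer by the steps that rebuild the alkene. It would become attractive only if step 9 could not be made selective.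

**Alternative 3:** The cut is C5'–C6', at the stereocentre. Carbamate A7 (arene to C5') would be lithiated at C5' with s-BuLi/(+)-sparteine and trapped with (E)-alkenyl boronate A8 (C6'–C16'). 1,2-Migration with loss of the carbamate gives secondary allylic boronate A6, and stereoretentive oxidation of the C–B bond would install the C5' hydroxyl directly.
- Merits: this is the most convergent of the four plans. Both fragments are achiral, the stereocentre is made in the coupling by reagent control, C5' needs no protecting group, and no sulfone has to be removed. The chosen route cannot match these points.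
- Weak points: A7 offers s-BuLi competing acidic sites (the benzylic–allylic C1' methylene and the positions ortho to the methoxy groups). A8 is a β,β-disubstituted alkenyl boronate whose hindered ate complex may form reversibly and erode enantiomeric purity. A6 can undergo 1,3-borotropic shift before oxidation. A stoichiometric chiral diamine is consumed at −78 °C at the most valuable stage. A8 also still needs a C–C bond made next to C8', so the allylic coupling problem is moved, not removed.
- Comparison: the chosen plan sets against the higher convergence that its stereocentre is made early on a seven-carbon molecule, where purity can be measured and corrected, and that its fragment union creates no stereochemical information that could be lost.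

Key step: step 17

Assumption: the (S)-configured phosphoric acid of step 9 is taken to direct the allenylboronate to the Si face of enal 11, the mirror image of the Re-face preference established for the (R)-acid with aryl and alkenyl aldehydes; the configuration of 13 is to be confirmed (Mosher esters) before material is carried forward.

## Route

Step 1
Reactants: 1 4-methoxy-2-methylphenol
Product: 3 2-hydroxy-5-methoxy-3-methylbenzaldehyde, via hydroxymethyl phenol 2 (not isolated)
Conditions: MgCl2, Et3N, (CH2O)n, MeCN, reflux; aq. HCl work-up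
Reagents that add atoms: formaldehyde (as paraformaldehyde), C=O
Why: Magnesium-mediated ortho-formylation of a phenol (Casnati–Skattebøl): the magnesium phenoxide should direct formaldehyde to the only free ortho position, and intermediate 2 is oxidised in the flask by a second equivalent of formaldehyde through hydride transfer.

Step 2
Reactants: 3 2-hydroxy-5-methoxy-3-methylbenzaldehyde
Product: 4 2,5-dimethoxy-3-methylbenzaldehyde
Conditions: MeI, K2CO3, DMF, rt
Reagents that add atoms: iodomethane, CI
Why: Williamson methylation of a phenol acidified by the ortho-formyl group; no other nucleophilic site is present.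

Step 3
Reactants: 4 2,5-dimethoxy-3-methylbenzaldehyde
Product: 5 (2,5-dimethoxy-3-methylphenyl)methanol
Conditions: NaBH4, MeOH, 0 °C
Reagents that add atoms: none
Why: Borohydride reduction of an aryl aldehyde to the benzylic alcohol.

Step 4
Reactants: 5 (2,5-dimethoxy-3-methylphenyl)methanol
Product: 6 1-(chloromethyl)-2,5-dimethoxy-3-methylbenzene
Conditions: SOCl2, pyridine (cat.), CH2Cl2, 0 °C → rt
Reagents that add atoms: thionyl chloride, O=S(Cl)Cl
Why: Chlorodehydroxylation through the chlorosulfite; the electron-rich benzylic chloride should be used soon after preparation because such halides self-alkylate on storage.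

Step 5
Reactants: 7 prenyl acetate (3-methylbut-2-enyl acetate)
Product: 8 (2E)-4-hydroxy-3-methylbut-2-enyl acetate
Conditions: SeO2 (cat.), t-BuOOH, salicylic acid (cat.), CH2Cl2, rt
Reagents that add atoms: selenium dioxide (catalytic oxygen carrier), O=[Se]=O; tert-butyl hydroperoxide (stoichiometric oxygen source), CC(C)(C)OO
Why: Riley-type allylic oxidation (ene reaction, then [2,3]-sigmatropic shift) is selective for the E methyl group of a trisubstituted alkene; the acetoxy-bearing methylene is deactivated.

Step 6
Reactants: 8 (2E)-4-hydroxy-3-methylbut-2-enyl acetate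
Product: 9 (2E)-4-(tert-butyldimethylsilyloxy)-3-methylbut-2-enyl acetate
Conditions: TBSCl, imidazole, CH2Cl2, 0 °C → rt
Reagents that add atoms: tert-butyldimethylsilyl chloride, CC(C)(C)[Si](C)(C)Cl
Why: Standard silylation of a primary alcohol; this differentiates the two ends of the C5 unit.

Step 7
Reactants: 9 (2E)-4-(tert-butyldimethylsilyloxy)-3-methylbut-2-enyl acetate
Product: 10 (2E)-4-(tert-butyldimethylsilyloxy)-3-methylbut-2-en-1-ol
Conditions: K2CO3 (cat.), MeOH, 0 °C
Reagents that add atoms: none
Why: Base-catalysed transesterification removes the acetate; the TBS ether is stable to carbonate in methanol.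

Step 8
Reactants: 10 (2E)-4-(tert-butyldimethylsilyloxy)-3-methylbut-2-en-1-ol
Product: 11 (2E)-4-(tert-butyldimethylsilyloxy)-3-methylbut-2-enal
Conditions: MnO2, CH2Cl2, rt
Reagents that add atoms: none
Why: Neutral heterogeneous oxidation of an allylic alcohol; it should give the enal without E/Z isomerisation or loss of the silyl ether.

Step 9
Reactants: 11 (2E)-4-(tert-butyldimethylsilyloxy)-3-methylbut-2-enal
Product: 13 (4S,5E)-7-(tert-butyldimethylsilyloxy)-6-methylhept-5-en-1-yn-4-ol, via pinacol borate ester 12 (not isolated)
Conditions: allenylboronic acid pinacol ester, (S)-TRIP phosphoric acid [(S)-3,3'-bis(2,4,6-triisopropylphenyl)-1,1'-binaphthyl-2,2'-diyl hydrogen phosphate] (cat.), 4 Å MS, toluene, −20 °C; aq. work-up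
Reagents that add atoms: allenylboronic acid pinacol ester, C=C=CB1OC(C)(C)C(C)(C)O1
Why: Chiral phosphoric acid-catalysed allenylboration (SE2′ propargylation) through a closed six-membered transition state in which the acid binds a boronate oxygen and the formyl hydrogen. The (S)-acid should deliver the allenyl γ-carbon to the Si face of 11, which sets C5' as S, and reaction through the γ-carbon gives the homopropargylic, not the allenic, alcohol.

Step 10
Reactants: 13 (4S,5E)-7-(tert-butyldimethylsilyloxy)-6-methylhept-5-en-1-yn-4-ol
Product: 14 (4S,5E)-4,7-bis(tert-butyldimethylsilyloxy)-6-methylhept-5-en-1-yne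
Conditions: TBSCl, imidazole, DMAP (cat.), DMF, rt
Reagents that add atoms: tert-butyldimethylsilyl chloride, CC(C)(C)[Si](C)(C)Cl
Why: Silylation of the secondary alcohol under non-ionising conditions; the C5' configuration is not touched.

Step 11
Reactants: 14 (4S,5E)-4,7-bis(tert-butyldimethylsilyloxy)-6-methylhept-5-en-1-yne and 6 1-(chloromethyl)-2,5-dimethoxy-3-methylbenzene
Product: 16 1-[(2E,5S,6E)-5,8-bis(tert-butyldimethylsilyloxy)-3,7-dimethylocta-2,6-dienyl]-2,5-dimethoxy-3-methylbenzene, via alkenyldimethylalane 15 (not isolated)
Conditions: AlMe3, Cp2ZrCl2 (cat.), CH2Cl2, 0 °C → rt; then 6, Pd(PPh3)4 (cat.), THF, rt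
Reagents that add atoms: trimethylaluminium, C[Al](C)C
Why: Negishi zirconium-catalysed carboalumination adds methyl and aluminium syn across the terminal alkyne with aluminium on the terminal carbon, which fixes the C2'=C3' alkene as E. Palladium-catalysed cross-coupling of alkenylalane 15 with the benzylic chloride proceeds with retention of geometry. The trisubstituted C6'=C7' alkene does not carbometalate and silyl ethers are tolerated.

Step 12
Reactants: 16 1-[(2E,5S,6E)-5,8-bis(tert-butyldimethylsilyloxy)-3,7-dimethylocta-2,6-dienyl]-2,5-dimethoxy-3-methylbenzene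
Product: 17 (2E,4S,6E)-4-(tert-butyldimethylsilyloxy)-8-(2,5-dimethoxy-3-methylphenyl)-2,6-dimethylocta-2,6-dien-1-ol
Conditions: (+)-camphor-10-sulfonic acid (cat.), MeOH/CH2Cl2, 0 °C; Et3N quench
Reagents that add atoms: none
Why: Acid-catalysed methanolysis of silyl ethers is governed by steric access to silicon, so the primary C8' ether should cleave well before the secondary C5' ether; the reaction is quenched when 16 is consumed.

Step 13
Reactants: 17 (2E,4S,6E)-4-(tert-butyldimethylsilyloxy)-8-(2,5-dimethoxy-3-methylphenyl)-2,6-dimethylocta-2,6-dien-1-ol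
Product: 18 1-[(2E,5S,6E)-8-bromo-5-(tert-butyldimethylsilyloxy)-3,7-dimethylocta-2,6-dienyl]-2,5-dimethoxy-3-methylbenzene
Conditions: CBr4, PPh3, CH2Cl2, −20 → 0 °C
Reagents that add atoms: carbon tetrabromide, BrC(Br)(Br)Br
Why: Appel bromination: bromide displaces the oxyphosphonium group at the primary allylic carbon by SN2 without allylic transposition, under neutral conditions that spare the C5' silyl ether.

Step 14
Reactants: 19 geranyl bromide [(2E)-1-bromo-3,7-dimethylocta-2,6-diene]
Product: 20 geranyl phenyl sulfone {[(2E)-3,7-dimethylocta-2,6-dienyl]sulfonylbenzene}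
Conditions: PhSO2Na, DMF, rt
Reagents that add atoms: sodium benzenesulfinate, [Na+].[O-]S(=O)c1ccccc1
Why: SN2 S-alkylation of the sulfinate at the primary allylic bromide gives the stable sulfone with the E geometry retained.

Step 15
Reactants: 20 geranyl phenyl sulfone
Product: 21 (2E,6E)-2,6-dimethyl-8-(phenylsulfonyl)octa-2,6-dien-1-ol
Conditions: SeO2 (cat.), t-BuOOH, salicylic acid (cat.), CH2Cl2, rt
Reagents that add atoms: selenium dioxide (catalytic oxygen carrier), O=[Se]=O; tert-butyl hydroperoxide (stoichiometric oxygen source), CC(C)(C)OO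
Why: Riley-type allylic oxidation; the sulfonyl group deactivates the nearer alkene, so the ene reaction should take place at the distal alkene and oxidise its E methyl group.

Step 16
Reactants: 21 (2E,6E)-2,6-dimethyl-8-(phenylsulfonyl)octa-2,6-dien-1-ol
Product: 22 tert-butyl{[(2E,6E)-2,6-dimethyl-8-(phenylsulfonyl)octa-2,6-dienyl]oxy}dimethylsilane
Conditions: TBSCl, imidazole, CH2Cl2, rt
Reagents that add atoms: tert-butyldimethylsilyl chloride, CC(C)(C)[Si](C)(C)Cl
Why: Silylation removes the acidic hydroxyl proton so that one equivalent of base suffices in step 17.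

Step 17
Reactants: 22 tert-butyl{[(2E,6E)-2,6-dimethyl-8-(phenylsulfonyl)octa-2,6-dienyl]oxy}dimethylsilane and 18 1-[(2E,5S,6E)-8-bromo-5-(tert-butyldimethylsilyloxy)-3,7-dimethylocta-2,6-dienyl]-2,5-dimethoxy-3-methylbenzene
Product: 24 1-[(2E,5S,6E,10E,14E)-5,16-bis(tert-butyldimethylsilyloxy)-3,7,11,15-tetramethyl-9-(phenylsulfonyl)hexadeca-2,6,10,14-tetraenyl]-2,5-dimethoxy-3-methylbenzene (both C9' epimers), via α-lithio sulfone 23 (not isolated)
Conditions: n-BuLi, THF, −78 °C; then 18 in THF, −78 → −30 °C
Reagents that add atoms: n-butyllithium, [Li]CCCC (supplies only the lithium of intermediate 23; 24 keeps no atom from it)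
Why: n-BuLi removes the proton on C9' of 22, which is acidified by the sulfonyl group and the adjacent alkene, to give sulfonyl-stabilised allyl anion 23. The anion should react through its α-carbon in a direct SN2 displacement of bromide from the primary allylic C8' of 18, forming the C8'–C9' bond. The closest known reaction type is the alkylation of lithiated prenyl-type aryl sulfones with allylic halides, the classical head-to-tail union of isoprenoid units. No ring is closed. The sulfonyl-bearing C9' becomes a stereocentre without control; both epimers are carried on because step 18 removes the centre. The step needs α- rather than γ-alkylation, which the sulfonyl group and the fully substituted γ-carbon C11' secure. It needs SN2 rather than SN2′, which is favoured because C8' is an unhindered primary carbon next to the fully substituted C7', whereas the SN2′ terminus C6' is flanked by the silyloxy-bearing C5'. It also needs mono-alkylation, and the product's remaining α-hydrogen is on a hindered tertiary carbon. The stabilised carbanion is weakly basic at −78 °C, so elimination from 18 should not compete, and the four E alkenes and the C5' silyl ether, three bonds from the reacting carbon, are not involved.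

Step 18
Reactants: 24 coupled C9' sulfone (both epimers)
Product: 25 1-[(2E,5S,6E,10E,14E)-5,16-bis(tert-butyldimethylsilyloxy)-3,7,11,15-tetramethylhexadeca-2,6,10,14-tetraenyl]-2,5-dimethoxy-3-methylbenzene
Conditions: LiBHEt3, PdCl2(dppf) (cat.), THF, 0 °C
Reagents that add atoms: none
Why: Palladium-catalysed reductive desulfonylation: zerovalent palladium, formed from PdCl2(dppf) by hydride, ionises the allylic C–S bond to a π-allyl complex spanning C9'–C11'. Hydride should be delivered to the less substituted terminus C9', so the C10'=C11' alkene keeps its position and E geometry. Silyl ethers are not ionised under these conditions.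

Step 19
Reactants: 25 bis-silyl ether
Product: 26 (2E,6E,10E,12S,14E)-16-(2,5-dimethoxy-3-methylphenyl)-2,6,10,14-tetramethylhexadeca-2,6,10,14-tetraene-1,12-diol
Conditions: Bu4NF, THF, rt
Reagents that add atoms: none
Why: Fluoride cleaves both silyl ethers under non-acidic conditions, so the allylic C5' carbinol cannot ionise.

Step 20
Reactants: 26 diol dimethyl ether
Product: 27 2-[(2E,5S,6E,10E,14E)-5,16-dihydroxy-3,7,11,15-tetramethylhexadeca-2,6,10,14-tetraenyl]-6-methylcyclohexa-2,5-diene-1,4-dione
Conditions: (NH4)2Ce(NO3)6, MeCN/H2O, 0 °C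
Reagents that add atoms: water, O
Why: Oxidative demethylation of a 1,4-dimethoxyarene by tetravalent cerium: two one-electron oxidations with ipso attack of water and loss of methanol give the quinone. At 0 °C with short contact the isolated alkenes and the two alcohols should not be oxidised.

Step 21
Reactants: 27 quinone
Product: 28 2-[(2E,5S,6E,10E,14E)-5,16-dihydroxy-3,7,11,15-tetramethylhexadeca-2,6,10,14-tetraenyl]-6-methylbenzene-1,4-diol
Conditions: Na2S2O4, Et2O/H2O, rt, under argon
Reagents that add atoms: none
Why: Dithionite reduces the quinone to the hydroquinone under neutral conditions that leave alkenes and allylic alcohols alone; the product is to be handled with exclusion of air.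

## Compound list

1 | 4-methoxy-2-methylphenol | COc1ccc(O)c(C)c1 | starting material
2 | 2-(hydroxymethyl)-4-methoxy-6-methylphenol (magnesium phenoxide in the flask) | OCc1cc(OC)cc(C)c1O | intermediate (not isolated)
3 | 2-hydroxy-5-methoxy-3-methylbenzaldehyde | O=Cc1cc(OC)cc(C)c1O | intermediate
4 | 2,5-dimethoxy-3-methylbenzaldehyde | O=Cc1cc(OC)cc(C)c1OC | intermediate
5 | (2,5-dimethoxy-3-methylphenyl)methanol | OCc1cc(OC)cc(C)c1OC | intermediate
6 | 1-(chloromethyl)-2,5-dimethoxy-3-methylbenzene | ClCc1cc(OC)cc(C)c1OC | intermediate
7 | prenyl acetate (3-methylbut-2-enyl acetate) | CC(C)=CCOC(C)=O | starting material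
8 | (2E)-4-hydroxy-3-methylbut-2-enyl acetate | CC(=O)OC/C=C(\C)CO | intermediate
9 | (2E)-4-(tert-butyldimethylsilyloxy)-3-methylbut-2-enyl acetate | CC(=O)OC/C=C(\C)CO[Si](C)(C)C(C)(C)C | intermediate
10 | (2E)-4-(tert-butyldimethylsilyloxy)-3-methylbut-2-en-1-ol | OC/C=C(\C)CO[Si](C)(C)C(C)(C)C | intermediate
11 | (2E)-4-(tert-butyldimethylsilyloxy)-3-methylbut-2-enal | O=C/C=C(\C)CO[Si](C)(C)C(C)(C)C | intermediate
12 | 2-{[(4S,5E)-7-(tert-butyldimethylsilyloxy)-6-methylhept-5-en-1-yn-4-yl]oxy}-4,4,5,5-tetramethyl-1,3,2-dioxaborolane | C#CC[C@H](OB1OC(C)(C)C(C)(C)O1)/C=C(\C)CO[Si](C)(C)C(C)(C)C | intermediate (not isolated)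
13 | (4S,5E)-7-(tert-butyldimethylsilyloxy)-6-methylhept-5-en-1-yn-4-ol | C#CC[C@H](O)/C=C(\C)CO[Si](C)(C)C(C)(C)C | intermediate
14 | (4S,5E)-4,7-bis(tert-butyldimethylsilyloxy)-6-methylhept-5-en-1-yne | C#CC[C@H](O[Si](C)(C)C(C)(C)C)/C=C(\C)CO[Si](C)(C)C(C)(C)C | intermediate
15 | [(1E,4S,5E)-4,7-bis(tert-butyldimethylsilyloxy)-2,6-dimethylhepta-1,5-dienyl]dimethylalane | C[Al](C)/C=C(\C)C[C@H](O[Si](C)(C)C(C)(C)C)/C=C(\C)CO[Si](C)(C)C(C)(C)C | intermediate (not isolated)
16 | 1-[(2E,5S,6E)-5,8-bis(tert-butyldimethylsilyloxy)-3,7-dimethylocta-2,6-dienyl]-2,5-dimethoxy-3-methylbenzene | CC(C)(C)[Si](C)(C)OC/C(C)=C/[C@@H](O[Si](C)(C)C(C)(C)C)C/C(C)=C/Cc1cc(OC)cc(C)c1OC | intermediate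
17 | (2E,4S,6E)-4-(tert-butyldimethylsilyloxy)-8-(2,5-dimethoxy-3-methylphenyl)-2,6-dimethylocta-2,6-dien-1-ol | OC/C(C)=C/[C@@H](O[Si](C)(C)C(C)(C)C)C/C(C)=C/Cc1cc(OC)cc(C)c1OC | intermediate
18 | 1-[(2E,5S,6E)-8-bromo-5-(tert-butyldimethylsilyloxy)-3,7-dimethylocta-2,6-dienyl]-2,5-dimethoxy-3-methylbenzene | BrC/C(C)=C/[C@@H](O[Si](C)(C)C(C)(C)C)C/C(C)=C/Cc1cc(OC)cc(C)c1OC | intermediate
19 | geranyl bromide [(2E)-1-bromo-3,7-dimethylocta-2,6-diene] | CC(C)=CCC/C(C)=C/CBr | starting material
20 | geranyl phenyl sulfone {[(2E)-3,7-dimethylocta-2,6-dienyl]sulfonylbenzene} | CC(C)=CCC/C(C)=C/CS(=O)(=O)c1ccccc1 | intermediate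
21 | (2E,6E)-2,6-dimethyl-8-(phenylsulfonyl)octa-2,6-dien-1-ol | C/C(=C\CC/C(C)=C/CS(=O)(=O)c1ccccc1)CO | intermediate
22 | tert-butyl{[(2E,6E)-2,6-dimethyl-8-(phenylsulfonyl)octa-2,6-dienyl]oxy}dimethylsilane | C/C(=C\CC/C(C)=C/CS(=O)(=O)c1ccccc1)CO[Si](C)(C)C(C)(C)C | intermediate
23 | α-lithio derivative of 22 (lithium on the sulfonyl-bearing carbon) | [Li]C(/C=C(\C)CC/C=C(\C)CO[Si](C)(C)C(C)(C)C)S(=O)(=O)c1ccccc1 | intermediate (not isolated)
24 | 1-[(2E,5S,6E,10E,14E)-5,16-bis(tert-butyldimethylsilyloxy)-3,7,11,15-tetramethyl-9-(phenylsulfonyl)hexadeca-2,6,10,14-tetraenyl]-2,5-dimethoxy-3-methylbenzene (both C9' epimers) | C/C(=C\CC/C(C)=C/C(C/C(C)=C/[C@@H](O[Si](C)(C)C(C)(C)C)C/C(C)=C/Cc1cc(OC)cc(C)c1OC)S(=O)(=O)c1ccccc1)CO[Si](C)(C)C(C)(C)C | intermediate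
25 | 1-[(2E,5S,6E,10E,14E)-5,16-bis(tert-butyldimethylsilyloxy)-3,7,11,15-tetramethylhexadeca-2,6,10,14-tetraenyl]-2,5-dimethoxy-3-methylbenzene | C/C(=C\CC/C(C)=C/CC/C(C)=C/[C@@H](O[Si](C)(C)C(C)(C)C)C/C(C)=C/Cc1cc(OC)cc(C)c1OC)CO[Si](C)(C)C(C)(C)C | intermediate
26 | (2E,6E,10E,12S,14E)-16-(2,5-dimethoxy-3-methylphenyl)-2,6,10,14-tetramethylhexadeca-2,6,10,14-tetraene-1,12-diol | C/C(=C\CC/C(C)=C/CC/C(C)=C/[C@@H](O)C/C(C)=C/Cc1cc(OC)cc(C)c1OC)CO | intermediate
27 | 2-[(2E,5S,6E,10E,14E)-5,16-dihydroxy-3,7,11,15-tetramethylhexadeca-2,6,10,14-tetraenyl]-6-methylcyclohexa-2,5-diene-1,4-dione | C/C(=C\CC/C(C)=C/CC/C(C)=C/[C@@H](O)C/C(C)=C/CC1=CC(=O)C=C(C)C1=O)CO | intermediate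
28 | 2-[(2E,5S,6E,10E,14E)-5,16-dihydroxy-3,7,11,15-tetramethylhexadeca-2,6,10,14-tetraenyl]-6-methylbenzene-1,4-diol | C/C(=C\CC/C(C)=C/CC/C(C)=C/[C@@H](O)C/C(C)=C/Cc1cc(O)cc(C)c1O)CO | target

## Step count and least certain steps

Total: 21 steps. Longest linear sequence: 14 steps (from 7: steps 5–13 and 17–21). Side branches: arene, steps 1–4; tail, steps 14–16.

**Step 17 (key step).**
- Most likely failure: the carbanion acts as a base toward the γ-silyloxy allylic bromide (1,4-elimination), attacks in the SN2′ sense, or the bromide rearranges before it is consumed. The longest branch of the synthesis would be lost at the point of union.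
- Fallback: the same C8'–C9' alkylation is moved to the front, onto the simplest possible electrophile, and the head is built afterwards on the joined chain. It sets out from 8 and 22 and returns at 25.
- Appel bromination of 8 gives (2E)-4-bromo-3-methylbut-2-enyl acetate F1. Anion 23 is alkylated with it to (2E,6E,10E)-12-(tert-butyldimethylsilyloxy)-3,7,11-trimethyl-5-(phenylsulfonyl)dodeca-2,6,10-trienyl acetate F2.
- K2CO3 in MeOH gives (2E,6E,10E)-12-(tert-butyldimethylsilyloxy)-3,7,11-trimethyl-5-(phenylsulfonyl)dodeca-2,6,10-trien-1-ol F3. The acetate is removed first because an allylic acetate would itself be reduced by palladium and hydride.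
- LiBHEt3/PdCl2(dppf) gives (2E,6E,10E)-12-(tert-butyldimethylsilyloxy)-3,7,11-trimethyldodeca-2,6,10-trien-1-ol F4, and MnO2 gives (2E,6E,10E)-12-(tert-butyldimethylsilyloxy)-3,7,11-trimethyldodeca-2,6,10-trienal F5.
- Propargylation as in step 9 gives, through the pinacol borate ester of the new carbinol F6, (4S,5E,9E,13E)-15-(tert-butyldimethylsilyloxy)-6,10,14-trimethylpentadeca-5,9,13-trien-1-yn-4-ol F7. Silylation gives (4S,5E,9E,13E)-4,15-bis(tert-butyldimethylsilyloxy)-6,10,14-trimethylpentadeca-5,9,13-trien-1-yne F8.
- Carboalumination to the (E)-alkenyldimethylalane of the full chain F9 and coupling with 6 as in step 11 give 25.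

**Step 9.**
- Most likely failure: insufficient facial discrimination on a β,β-disubstituted enal that carries a coordinating silyloxy group, or induction in the sense opposite to the one assumed.
- Fallback: kinetic resolution instead of asymmetric addition, at the cost of half the material. It sets out from 11 and returns at 13.
- Zinc-mediated Barbier addition of propargyl bromide to 11 gives racemic (5E)-7-(tert-butyldimethylsilyloxy)-6-methylhept-5-en-1-yn-4-ol F10.
- Candida antarctica lipase B with vinyl acetate should acylate the R enantiomer, in which the alkenyl group is the large and the propargyl group the medium substituent, to (4R,5E)-7-(tert-butyldimethylsilyloxy)-6-methylhept-5-en-1-yn-4-yl acetate F11. Unreacted 13 is separated.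

**Step 11.**
- Most likely failure: ionisation or cleavage of the allylic silyl ethers by the Lewis-acidic aluminium–zirconium system, or slow transfer of the alkenyl group to palladium with the electron-rich benzylic chloride, so that protodemetalation and benzyl homocoupling take over.
- Fallback: the polarity of the cross-coupling is reversed. It sets out from 14 (through alane 15) and 6 and returns at 16.
- Iodinolysis of 15 gives (1E,4S,5E)-4,7-bis(tert-butyldimethylsilyloxy)-1-iodo-2,6-dimethylhepta-1,5-diene F12, which is isolated and purified.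
- Zinc insertion into 6 (Zn, LiCl, THF) gives (2,5-dimethoxy-3-methylbenzyl)zinc chloride F13, and Negishi coupling of the two with Pd(PPh3)4 gives 16.

**Step 12.**
- Most likely failure: loss of the secondary silyl ether together with the primary one, or silyl migration, because both ethers are allylic and differ only in steric access.
- Fallback: the differentiation is made by acylation instead. It sets out from 16 and returns at 17.
- Bu4NF removes both silyl groups to give (2E,4S,6E)-8-(2,5-dimethoxy-3-methylphenyl)-2,6-dimethylocta-2,6-diene-1,4-diol F14.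
- Pivaloyl chloride in pyridine at 0 °C acylates the primary hydroxyl to (2E,4S,6E)-8-(2,5-dimethoxy-3-methylphenyl)-4-hydroxy-2,6-dimethylocta-2,6-dienyl pivalate F15.
- TBSOTf/2,6-lutidine gives (2E,4S,6E)-4-(tert-butyldimethylsilyloxy)-8-(2,5-dimethoxy-3-methylphenyl)-2,6-dimethylocta-2,6-dienyl pivalate F16, and i-Bu2AlH at −78 °C removes the pivalate to give 17.

**Step 18.**
- Most likely failure: hydride delivery to the wrong allyl terminus (C11'), which moves the alkene to C9'=C10', or erosion of E geometry through syn–anti interconversion of the π-allyl intermediate.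
- Fallback: desulfonylation by electron transfer, which has no metal–allyl intermediate. Buffered sodium amalgam (Na/Hg, Na2HPO4, MeOH/THF, −20 °C) fragments the sulfone radical anion, and the resulting allyl anion is protonated. It sets out from 24, returns at 25 and makes no new compound. The allylic silyl ether and the arene should tolerate these conditions, but positional purity would have to be checked.

**Step 20.**
- Most likely failure: over-oxidation at the free allylic alcohols or at the doubly activated C1' methylene while the arene is being oxidised.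
- Fallback: the order of the last operations is changed so that the alcohols are masked during the oxidation. It sets out from 25 and returns at 27.
- (NH4)2Ce(NO3)6 on 25 gives 2-[(2E,5S,6E,10E,14E)-5,16-bis(tert-butyldimethylsilyloxy)-3,7,11,15-tetramethylhexadeca-2,6,10,14-tetraenyl]-6-methylcyclohexa-2,5-diene-1,4-dione F17.
- Pyridine-buffered HF·pyridine in THF then removes both silyl groups without exposing the base-sensitive quinone to fluoride ion, giving 27.

## Further compounds

F1 | step 17 | (2E)-4-bromo-3-methylbut-2-enyl acetate | CC(=O)OC/C=C(\C)CBr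
F2 | step 17 | (2E,6E,10E)-12-(tert-butyldimethylsilyloxy)-3,7,11-trimethyl-5-(phenylsulfonyl)dodeca-2,6,10-trienyl acetate | C/C(=C\CC/C(C)=C/C(C/C(C)=C/COC(C)=O)S(=O)(=O)c1ccccc1)CO[Si](C)(C)C(C)(C)C
F3 | step 17 | (2E,6E,10E)-12-(tert-butyldimethylsilyloxy)-3,7,11-trimethyl-5-(phenylsulfonyl)dodeca-2,6,10-trien-1-ol | C/C(=C\CC/C(C)=C/C(C/C(C)=C/CO)S(=O)(=O)c1ccccc1)CO[Si](C)(C)C(C)(C)C
F4 | step 17 | (2E,6E,10E)-12-(tert-butyldimethylsilyloxy)-3,7,11-trimethyldodeca-2,6,10-trien-1-ol | C/C(=C\CC/C(C)=C/CC/C(C)=C/CO)CO[Si](C)(C)C(C)(C)C
F5 | step 17 | (2E,6E,10E)-12-(tert-butyldimethylsilyloxy)-3,7,11-trimethyldodeca-2,6,10-trienal | C/C(=C\CC/C(C)=C/CC/C(C)=C/C=O)CO[Si](C)(C)C(C)(C)C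
F6 | step 17 | 2-{[(4S,5E,9E,13E)-15-(tert-butyldimethylsilyloxy)-6,10,14-trimethylpentadeca-5,9,13-trien-1-yn-4-yl]oxy}-4,4,5,5-tetramethyl-1,3,2-dioxaborolane | C/C(=C\CC/C(C)=C/CC/C(C)=C/[C@@H](OB1OC(C)(C)C(C)(C)O1)CC#C)CO[Si](C)(C)C(C)(C)C
F7 | step 17 | (4S,5E,9E,13E)-15-(tert-butyldimethylsilyloxy)-6,10,14-trimethylpentadeca-5,9,13-trien-1-yn-4-ol | C/C(=C\CC/C(C)=C/CC/C(C)=C/[C@@H](O)CC#C)CO[Si](C)(C)C(C)(C)C
F8 | step 17 | (4S,5E,9E,13E)-4,15-bis(tert-butyldimethylsilyloxy)-6,10,14-trimethylpentadeca-5,9,13-trien-1-yne | C/C(=C\CC/C(C)=C/CC/C(C)=C/[C@@H](O[Si](C)(C)C(C)(C)C)CC#C)CO[Si](C)(C)C(C)(C)C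
F9 | step 17 | [(1E,4S,5E,9E,13E)-4,15-bis(tert-butyldimethylsilyloxy)-2,6,10,14-tetramethylpentadeca-1,5,9,13-tetraenyl]dimethylalane | C/C(=C\CC/C(C)=C/CC/C(C)=C/[C@@H](O[Si](C)(C)C(C)(C)C)C/C(C)=C/[Al](C)C)CO[Si](C)(C)C(C)(C)C
F10 | step 9 | racemic (5E)-7-(tert-butyldimethylsilyloxy)-6-methylhept-5-en-1-yn-4-ol | C#CCC(O)/C=C(\C)CO[Si](C)(C)C(C)(C)C
F11 | step 9 | (4R,5E)-7-(tert-butyldimethylsilyloxy)-6-methylhept-5-en-1-yn-4-yl acetate | C#CC[C@@H](OC(C)=O)/C=C(\C)CO[Si](C)(C)C(C)(C)C
F12 | step 11 | (1E,4S,5E)-4,7-bis(tert-butyldimethylsilyloxy)-1-iodo-2,6-dimethylhepta-1,5-diene | I/C=C(\C)C[C@H](O[Si](C)(C)C(C)(C)C)/C=C(\C)CO[Si](C)(C)C(C)(C)C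
F13 | step 11 | (2,5-dimethoxy-3-methylbenzyl)zinc chloride | Cl[Zn]Cc1cc(OC)cc(C)c1OC
F14 | step 12 | (2E,4S,6E)-8-(2,5-dimethoxy-3-methylphenyl)-2,6-dimethylocta-2,6-diene-1,4-diol | OC/C(C)=C/[C@@H](O)C/C(C)=C/Cc1cc(OC)cc(C)c1OC
F15 | step 12 | (2E,4S,6E)-8-(2,5-dimethoxy-3-methylphenyl)-4-hydroxy-2,6-dimethylocta-2,6-dienyl pivalate | CC(C)(C)C(=O)OC/C(C)=C/[C@@H](O)C/C(C)=C/Cc1cc(OC)cc(C)c1OC
F16 | step 12 | (2E,4S,6E)-4-(tert-butyldimethylsilyloxy)-8-(2,5-dimethoxy-3-methylphenyl)-2,6-dimethylocta-2,6-dienyl pivalate | CC(C)(C)C(=O)OC/C(C)=C/[C@@H](O[Si](C)(C)C(C)(C)C)C/C(C)=C/Cc1cc(OC)cc(C)c1OC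
F0 | step 18 | none | none
F17 | step 20 | 2-[(2E,5S,6E,10E,14E)-5,16-bis(tert-butyldimethylsilyloxy)-3,7,11,15-tetramethylhexadeca-2,6,10,14-tetraenyl]-6-methylcyclohexa-2,5-diene-1,4-dione | C/C(=C\CC/C(C)=C/CC/C(C)=C/[C@@H](O[Si](C)(C)C(C)(C)C)C/C(C)=C/CC1=CC(=O)C=C(C)C1=O)CO[Si](C)(C)C(C)(C)C
A1 | alternative 1 | 2-[(2E,5S,6E,10E,14E)-5,16-bis(tert-butyldimethylsilyloxy)-3,7,11,15-tetramethylhexadeca-2,6,10,14-tetraenyl]-4-methoxy-6-methylphenol | C/C(=C\CC/C(C)=C/CC/C(C)=C/[C@@H](O[Si](C)(C)C(C)(C)C)C/C(C)=C/Cc1cc(OC)cc(C)c1O)CO[Si](C)(C)C(C)(C)C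
A2 | alternative 1 | (4E,7S,8E,12E,16E)-7,18-bis(tert-butyldimethylsilyloxy)-5,9,13,17-tetramethyloctadeca-4,8,12,16-tetraen-1-yne | C/C(=C\CC/C(C)=C/CC/C(C)=C/[C@@H](O[Si](C)(C)C(C)(C)C)C/C(C)=C/CC#C)CO[Si](C)(C)C(C)(C)C
A3 | alternative 1 | pentacarbonyl[(2E)-1-methoxybut-2-enylidene]chromium | COC(/C=C/C)=[Cr](=C=O)(=C=O)(=C=O)(=C=O)=C=O
A4 | alternative 2 | (2S,4E)-6-(2,5-dimethoxy-3-methylphenyl)-2-[(4-methoxyphenyl)methoxy]-4-methylhex-4-enoic acid | OC(=O)[C@@H](OCc1ccc(OC)cc1)C/C(C)=C/Cc1cc(OC)cc(C)c1OC
A5 | alternative 2 | (2S)-1-(2,5-dimethoxy-3-methylphenyl)-3-methylbut-3-en-2-yl 2-[(4-methoxyphenyl)methoxy]acetate | C=C(C)[C@H](Cc1cc(OC)cc(C)c1OC)OC(=O)COCc1ccc(OC)cc1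
A6 | alternative 3 | 2-[(2E,5S,6E,10E,14E)-16-(tert-butyldimethylsilyloxy)-1-(2,5-dimethoxy-3-methylphenyl)-3,7,11,15-tetramethylhexadeca-2,6,10,14-tetraen-5-yl]-4,4,5,5-tetramethyl-1,3,2-dioxaborolane | C/C(=C\CC/C(C)=C/CC/C(C)=C/[C@@H](B1OC(C)(C)C(C)(C)O1)C/C(C)=C/Cc1cc(OC)cc(C)c1OC)CO[Si](C)(C)C(C)(C)C
A7 | alternative 3 | (3E)-5-(2,5-dimethoxy-3-methylphenyl)-3-methylpent-3-enyl N,N-diisopropylcarbamate | CC(C)N(C(C)C)C(=O)OCC/C(C)=C/Cc1cc(OC)cc(C)c1OC
A8 | alternative 3 | 2-[(1E,5E,9E)-11-(tert-butyldimethylsilyloxy)-2,6,10-trimethylundeca-1,5,9-trienyl]-4,4,5,5-tetramethyl-1,3,2-dioxaborolane | C/C(=C\CC/C(C)=C/CC/C(C)=C/B1OC(C)(C)C(C)(C)O1)CO[Si](C)(C)C(C)(C)C
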